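**Strategy.** The route rests on disconnecting ring A at the C4–C5 bond together with ring B at C9–C10 (labdane numbering), so that the whole decalin unfolds to an acyclic, farnesylacetone-derived (2S,3S)-epoxy alcohol. The feature exploited is the head-to-tail triprenyl pattern of rings A and B, with the oxygenated C18 on the quaternary C4. A titanocene-mediated radical cascade closes both rings in one operation, sets C4, C5, C9 and C10, and leaves the C8=C17 methylene. The C3 oxygen from the asymmetric epoxidation steers the fold and is removed at the end. The hydroxy acid side chain comes from an enantioselective proton-initiated lactonization and is attached by esterification.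

Key step: step 4

Remark: (5E,9E)-farnesylacetone is taken as a commercial single isomer; for the two reagent-controlled steps 7 and 11 the sense of induction is assigned by analogy (cyclization of homologous polyprenoic acids; hydrogenation of geranic acid), and the antipodal ligand is used if the opposite sense is found.

Step 1
Reactants: 1 (5E,9E)-farnesylacetone; 2 ethylene glycol
Product: 3 2-methyl-2-[(3E,7E)-4,8,12-trimethyltrideca-3,7,11-trien-1-yl]-1,3-dioxolane
Conditions: PPTS (cat.), benzene, reflux, Dean–Stark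
Reagents that add atoms: none
Why: Acid-catalysed ketalization with azeotropic removal of water masks the methyl ketone, which would otherwise trap a carbon radical in step 4; PPTS is too weak to protonate the trisubstituted alkenes.

Step 2
Reactants: 3
Product: 4 (2E,6E,10E)-2,6,10-trimethyl-13-(2-methyl-1,3-dioxolan-2-yl)trideca-2,6,10-trien-1-ol
Conditions: SeO2 (0.2 equiv), t-BuOOH (3 equiv), CH2Cl2, 0 °C to rt, stopped at partial conversion
Reagents that add atoms: selenium dioxide, O=[Se]=O (turned over by tert-butyl hydroperoxide, CC(C)(C)OO)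
Why: Catalytic Riley allylic oxidation (ene reaction, then [2,3]-sigmatropic shift) attacks the most electron-rich and least hindered terminal isopropylidene group and gives the (E)-allylic alcohol by the known E-selectivity of this reaction.

Step 3
Reactants: 4
Product: 5 [(2S,3S)-3-[(3E,7E)-3,7-dimethyl-10-(2-methyl-1,3-dioxolan-2-yl)deca-3,7-dien-1-yl]-2-methyloxiran-2-yl]methanol
Conditions: Ti(OiPr)4 (0.1 equiv), L-(+)-diethyl tartrate (0.12 equiv), t-BuOOH, 4 Å molecular sieves, CH2Cl2, −20 °C
Reagents that add atoms: tert-butyl hydroperoxide, CC(C)(C)OO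
Why: Sharpless asymmetric epoxidation: the allylic hydroxyl directs the titanium tartrate peroxide to the C3=C4 alkene only, and L-(+)-tartrate gives the (2S,3S)-epoxide, the same spatial sense as (3S)-2,3-oxidosqualene.

Step 4
Reactants: 5
Product: 7 3β,18-dihydroxy-14,15-dinorlabd-8(17)-en-13-one (5α-H, 9α-H, 10β-CH3, 4α-CH2OH, 4β-CH3), via cyclized ketal diol 6 (not isolated)
Conditions: Cp2TiCl2 (2.5 equiv), Mn dust (8 equiv), THF, rt, slow addition of 5 at high dilution; then 2 M HCl, THF, rt
Reagents that add atoms: water, O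
Why: Cp2TiCl (trivalent titanium, formed in the flask from Cp2TiCl2 and Mn) opens the epoxide by single-electron transfer at the C4–O bond to give the tertiary C4 radical, which adds to C5 of the C5=C10 alkene; the resulting C10 radical adds to C9 of the C8=C9 alkene, and a second Cp2TiCl removes a hydrogen atom from the C17 methyl of the tertiary C8 radical to leave the C8=C17 alkene. The closest known reaction is the titanocene-mediated radical cyclization of epoxypolyprenes (Nugent–RajanBabu reagent), and the acidic work-up cleaves the O–Ti bonds and the dioxolane. Ring A closes 6-endo-trig by the C4–C5 bond and ring B closes 6-endo-trig by the C9–C10 bond, each through a chair. C5, C10 and C9 follow from the chair–chair fold of the all-E chain in which the bulky C3–O–Ti group, fixed in step 3, is equatorial (5α-H, 10β-CH3, C11 equatorial); at the planar C4 radical the larger CH2O–Ti group should take the equatorial α site and the methyl the axial β site. The step needs C4–O rather than C3–O cleavage, secured by the tertiary radical, and 6-endo rather than 5-exo addition, secured by attack at the less substituted alkene carbons to give tertiary radicals. It also needs a stop after two rings, secured by the saturated ketal side chain that offers the C8 radical no π-acceptor.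

Step 5
Reactants: 7; 8 trimethyl phosphonoacetate
Product: 9 methyl (13E)-3β,18-dihydroxylabda-8(17),13-dien-15-oate
Conditions: 8 (3 equiv) pre-treated with NaH (2.8 equiv), THF, 0 °C; then 7, 65 °C; Z isomer removed by chromatography
Reagents that add atoms: none
Why: Horner–Wadsworth–Emmons olefination of the methyl ketone; the preformed phosphonate anion is too weakly basic to deprotonate the hydroxyl groups, and the E isomer (C12 anti to the ester) should predominate.

Step 6
Reactants: 10 geranyl bromide; 11 acetic acid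
Product: 12 (4E)-5,9-dimethyldeca-4,8-dienoic acid
Conditions: 11, LiN(i-Pr)2 (2.1 equiv), THF/DMPU, 0 °C; then 10, 0 °C to rt; dilute HCl work-up
Reagents that add atoms: none
Why: C-alkylation of the acetic acid dianion by SN2 displacement at the primary allylic bromide, which keeps the E geometry of the geranyl unit.

Step 7
Reactants: 12
Product: 13 (4aR,8aR)-5,5,8a-trimethyloctahydro-2H-chromen-2-one (trans-fused)
Conditions: (S)-2'-methoxy-1,1'-binaphthalen-2-ol (1.6 equiv), SnCl4 (1.5 equiv), toluene, −78 °C
Reagents that add atoms: none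
Why: Lewis acid-assisted chiral Brønsted acid (LBA) polyene cyclization: enantioface-selective protonation of the terminal alkene, antiperiplanar addition across the (E)-4,5-alkene in a chair and equatorial capture of the tertiary cation by the carboxyl oxygen set C4a and C8a together, trans by the E geometry and in absolute sense by the binaphthol.

Step 8
Reactants: 13
Product: 14 4-[(1R,2R)-2-hydroxy-2,6,6-trimethylcyclohexyl]butan-2-one
Conditions: MeLi (1.05 equiv), THF, −78 °C; aq. NH4Cl
Reagents that add atoms: methyllithium, [Li]C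
Why: Single addition of methyllithium to the lactone gives a lithium hemiketal alkoxide that is stable at low temperature and opens on protonation to the δ-hydroxy methyl ketone; the ring stereocenters are untouched.

Step 9
Reactants: 14; 8 trimethyl phosphonoacetate
Product: 15 methyl (2E)-5-[(1R,2R)-2-hydroxy-2,6,6-trimethylcyclohexyl]-3-methylpent-2-enoate
Conditions: 8 (3 equiv) pre-treated with NaH (2.8 equiv), THF, 0 °C; then 14, 65 °C; Z isomer removed by chromatography
Reagents that add atoms: none
Why: Horner–Wadsworth–Emmons olefination of the unhindered methyl ketone; the tertiary hydroxyl is not deprotonated by the phosphonate anion, and a geometrically pure E ester is needed for step 11.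

Step 10
Reactants: 15
Product: 16 (2E)-5-[(1R,2R)-2-hydroxy-2,6,6-trimethylcyclohexyl]-3-methylpent-2-enoic acid
Conditions: LiOH·H2O, THF/MeOH/H2O, rt; then dilute HCl to pH 4
Reagents that add atoms: lithium hydroxide, [Li+].[OH-]
Why: Saponification of the methyl ester under mild conditions that leave the E alkene and the tertiary alcohol unchanged.

Step 11
Reactants: 16
Product: 17 (3S)-5-[(1R,2R)-2-hydroxy-2,6,6-trimethylcyclohexyl]-3-methylpentanoic acid
Conditions: H2 (50 atm), Ru(OAc)2[(R)-BINAP] (1 mol %), MeOH, rt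
Reagents that add atoms: none
Why: Noyori asymmetric hydrogenation of a β,β-disubstituted acrylic acid, directed by the carboxylate, sets C3 under catalyst control in the manner of geranic acid to citronellic acid.

Step 12
Reactants: 9; 17
Product: 18 methyl (13E)-3β-hydroxy-18-{[(3S)-5-((1R,2R)-2-hydroxy-2,6,6-trimethylcyclohexyl)-3-methylpentanoyl]oxy}labda-8(17),13-dien-15-oate
Conditions: EDC·HCl (1.3 equiv), DMAP (0.2 equiv), CH2Cl2, 0 °C to rt
Reagents that add atoms: none
Why: Steglich esterification; the primary 18-hydroxyl should be acylated in preference to the secondary 3β-hydroxyl next to the quaternary C4, and the tertiary hydroxyl of 17 is inert.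

Step 13
Reactants: 18
Product: 19 the 3-O-(phenoxythiocarbonyl) derivative of 18
Conditions: PhOC(S)Cl (1.5 equiv), pyridine, DMAP (cat.), CH2Cl2, rt
Reagents that add atoms: O-phenyl chlorothionoformate, S=C(Cl)Oc1ccccc1
Why: Thioacylation of the only remaining secondary alcohol gives the thionocarbonate needed for the Barton–McCombie deoxygenation; the tertiary alcohol does not react.

Step 14
Reactants: 19
Product: 20 CNP0174687.1, methyl (13E)-18-{[(3S)-5-((1R,2R)-2-hydroxy-2,6,6-trimethylcyclohexyl)-3-methylpentanoyl]oxy}labda-8(17),13-dien-15-oate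
Conditions: Bu3SnH (2 equiv), AIBN (0.2 equiv), toluene, 100 °C
Reagents that add atoms: none
Why: Barton–McCombie radical deoxygenation: the tin radical adds to the thiocarbonyl sulfur, β-scission gives the secondary C3 radical, which takes hydrogen from Bu3SnH; no stereocenter is made and the alkenes, esters and tertiary alcohol are not touched.

**Compound list**

1 | (5E,9E)-6,10,14-trimethylpentadeca-5,9,13-trien-2-one (farnesylacetone) | CC(C)=CCC/C(C)=C/CC/C(C)=C/CCC(C)=O | starting material
2 | ethylene glycol | OCCO | starting material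
3 | 2-methyl-2-[(3E,7E)-4,8,12-trimethyltrideca-3,7,11-trien-1-yl]-1,3-dioxolane | CC(C)=CCC/C(C)=C/CC/C(C)=C/CCC1(C)OCCO1 | intermediate
4 | (2E,6E,10E)-2,6,10-trimethyl-13-(2-methyl-1,3-dioxolan-2-yl)trideca-2,6,10-trien-1-ol | OC/C(C)=C/CC/C(C)=C/CC/C(C)=C/CCC1(C)OCCO1 | intermediate
5 | [(2S,3S)-3-[(3E,7E)-3,7-dimethyl-10-(2-methyl-1,3-dioxolan-2-yl)deca-3,7-dien-1-yl]-2-methyloxiran-2-yl]methanol | OC[C@]1(C)O[C@H]1CC/C(C)=C/CC/C(C)=C/CCC2(C)OCCO2 | intermediate
6 | 3β,18-dihydroxy-14,15-dinorlabd-8(17)-en-13-one ethylene ketal | C=C1CC[C@H]2[C@](C)(CO)[C@@H](O)CC[C@]2(C)[C@H]1CCC3(C)OCCO3 | intermediate (not isolated)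
7 | 3β,18-dihydroxy-14,15-dinorlabd-8(17)-en-13-one | C=C1CC[C@H]2[C@](C)(CO)[C@@H](O)CC[C@]2(C)[C@H]1CCC(C)=O | intermediate
8 | trimethyl phosphonoacetate | COC(=O)CP(=O)(OC)OC | starting material
9 | methyl (13E)-3β,18-dihydroxylabda-8(17),13-dien-15-oate | C=C1CC[C@H]2[C@](C)(CO)[C@@H](O)CC[C@]2(C)[C@H]1CC/C(C)=C/C(=O)OC | intermediate
10 | geranyl bromide, (2E)-1-bromo-3,7-dimethylocta-2,6-diene | CC(C)=CCC/C(C)=C/CBr | starting material
11 | acetic acid | CC(=O)O | starting material
12 | (4E)-5,9-dimethyldeca-4,8-dienoic acid | CC(C)=CCC/C(C)=C/CCC(=O)O | intermediate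
13 | (4aR,8aR)-5,5,8a-trimethyloctahydro-2H-chromen-2-one | O=C1CC[C@@H]2C(C)(C)CCC[C@@]2(C)O1 | intermediate
14 | 4-[(1R,2R)-2-hydroxy-2,6,6-trimethylcyclohexyl]butan-2-one | CC(=O)CC[C@@H]1C(C)(C)CCC[C@@]1(C)O | intermediate
15 | methyl (2E)-5-[(1R,2R)-2-hydroxy-2,6,6-trimethylcyclohexyl]-3-methylpent-2-enoate | COC(=O)/C=C(C)/CC[C@@H]1C(C)(C)CCC[C@@]1(C)O | intermediate
16 | (2E)-5-[(1R,2R)-2-hydroxy-2,6,6-trimethylcyclohexyl]-3-methylpent-2-enoic acid | OC(=O)/C=C(C)/CC[C@@H]1C(C)(C)CCC[C@@]1(C)O | intermediate
17 | (3S)-5-[(1R,2R)-2-hydroxy-2,6,6-trimethylcyclohexyl]-3-methylpentanoic acid | OC(=O)C[C@@H](C)CC[C@@H]1C(C)(C)CCC[C@@]1(C)O | intermediate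
18 | methyl (13E)-3β-hydroxy-18-{[(3S)-5-((1R,2R)-2-hydroxy-2,6,6-trimethylcyclohexyl)-3-methylpentanoyl]oxy}labda-8(17),13-dien-15-oate | C=C1CC[C@H]2[C@](C)(COC(=O)C[C@@H](C)CC[C@@H]3C(C)(C)CCC[C@@]3(C)O)[C@@H](O)CC[C@]2(C)[C@H]1CC/C(C)=C/C(=O)OC | intermediate
19 | 3-O-(phenoxythiocarbonyl) derivative of 18 | C=C1CC[C@H]2[C@](C)(COC(=O)C[C@@H](C)CC[C@@H]3C(C)(C)CCC[C@@]3(C)O)[C@@H](OC(=S)Oc4ccccc4)CC[C@]2(C)[C@H]1CC/C(C)=C/C(=O)OC | intermediate
20 | CNP0174687.1 | C=C1CC[C@H]2[C@](C)(COC(=O)C[C@@H](C)CC[C@@H]3C(C)(C)CCC[C@@]3(C)O)CCC[C@]2(C)[C@H]1CC/C(C)=C/C(=O)OC | target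

**Step count and risks**

Total step count: 14. Longest linear sequence: 9 steps (steps 6 to 11, then 12 to 14).

Step 4. The radical chain may be cut short after ring A by early hydrogen abstraction, the face selectivity at the planar C4 radical may erode, and the unprotected C18 oxygen may be lost by β-elimination from a titanium-bound C4 species. The fallback changes the point of convergence so that the cascade runs on a C18 ester with no free hydroxyl next to the radical centre. Setting out from 5, esterification with acid 17 (EDC, DMAP, CH2Cl2) gives the epoxy ester, [(2S,3S)-3-[(3E,7E)-3,7-dimethyl-10-(2-methyl-1,3-dioxolan-2-yl)deca-3,7-dien-1-yl]-2-methyloxiran-2-yl]methyl (3S)-5-[(1R,2R)-2-hydroxy-2,6,6-trimethylcyclohexyl]-3-methylpentanoate F1. It is cyclized with catalytic Cp2TiCl2 (0.2 equiv), Mn, Me3SiCl and 2,4,6-collidine in THF, where the low standing concentration of trivalent titanium disfavours trapping of the C4 radical. This gives the cyclized ketal ester, the 13-ethylene ketal of the 18-acyloxy-3β-hydroxy-14,15-dinorlabd-8(17)-en-13-one F2, which is not isolated but hydrolysed with 1 M HCl in THF to the keto ester, 18-acyloxy-3β-hydroxy-14,15-dinorlabd-8(17)-en-13-one F3. Olefination of F3 with 8 as in step 5 comes back to the route at 18.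

Step 7. The enantioface discrimination in the protonation may be incomplete, and the cyclization may stop at monocyclic unsaturated acids. The fallback is a halonium-initiated instead of a proton-initiated cyclization. Setting out from 12, N-iodosuccinimide with a stoichiometric binaphthol-derived phosphoramidite (its enantiomer selected for the drawn configuration of F4) as nucleophilic chiral promoter (toluene, −40 °C) should give the iodo lactone, (4aR,6R,8aR)-6-iodo-5,5,8a-trimethyloctahydro-2H-chromen-2-one F4, with equatorial iodine from anti addition; it can be enriched by crystallization. Radical deiodination (Bu3SnH, AIBN, benzene, 80 °C) comes back to the route at 13.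

Step 2. Over-oxidation to the enal, oxidation at the internal allylic methyl groups and low conversion are likely. The fallback cuts the terminal prenyl unit and rebuilds it. Setting out from 3, N-bromosuccinimide in aqueous THF at 0 °C and then K2CO3 in methanol give the terminal epoxide, 2-[(3E,7E)-10-(3,3-dimethyloxiran-2-yl)-4,8-dimethyldeca-3,7-dien-1-yl]-2-methyl-1,3-dioxolane F5 (racemic; its stereocenter is lost in the next operation). HIO4 in aqueous THF at 0 °C cleaves it to the aldehyde, (4E,8E)-4,8-dimethyl-11-(2-methyl-1,3-dioxolan-2-yl)undeca-4,8-dienal F6. Wittig olefination with ethyl 2-(triphenylphosphoranylidene)propanoate (CH2Cl2, rt) gives the ester, ethyl (2E,6E,10E)-2,6,10-trimethyl-13-(2-methyl-1,3-dioxolan-2-yl)trideca-2,6,10-trienoate F7. Reduction of F7 with diisobutylaluminium hydride (i-Bu2AlH, CH2Cl2, −78 °C) comes back to the route at 4.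

**Further compounds**

F1 | step 4 | [(2S,3S)-3-[(3E,7E)-3,7-dimethyl-10-(2-methyl-1,3-dioxolan-2-yl)deca-3,7-dien-1-yl]-2-methyloxiran-2-yl]methyl (3S)-5-[(1R,2R)-2-hydroxy-2,6,6-trimethylcyclohexyl]-3-methylpentanoate | O=C(C[C@@H](C)CC[C@@H]1C(C)(C)CCC[C@@]1(C)O)OC[C@]2(C)O[C@H]2CC/C(C)=C/CC/C(C)=C/CCC3(C)OCCO3
F2 | step 4 | 13-ethylene ketal of 18-{[(3S)-5-((1R,2R)-2-hydroxy-2,6,6-trimethylcyclohexyl)-3-methylpentanoyl]oxy}-3β-hydroxy-14,15-dinorlabd-8(17)-en-13-one | C=C1CC[C@H]2[C@](C)(COC(=O)C[C@@H](C)CC[C@@H]3C(C)(C)CCC[C@@]3(C)O)[C@@H](O)CC[C@]2(C)[C@H]1CCC4(C)OCCO4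
F3 | step 4 | 18-{[(3S)-5-((1R,2R)-2-hydroxy-2,6,6-trimethylcyclohexyl)-3-methylpentanoyl]oxy}-3β-hydroxy-14,15-dinorlabd-8(17)-en-13-one | C=C1CC[C@H]2[C@](C)(COC(=O)C[C@@H](C)CC[C@@H]3C(C)(C)CCC[C@@]3(C)O)[C@@H](O)CC[C@]2(C)[C@H]1CCC(C)=O
F4 | step 7 | (4aR,6R,8aR)-6-iodo-5,5,8a-trimethyloctahydro-2H-chromen-2-one | O=C1CC[C@@H]2C(C)(C)[C@H](I)CC[C@@]2(C)O1
F5 | step 2 | 2-[(3E,7E)-10-(3,3-dimethyloxiran-2-yl)-4,8-dimethyldeca-3,7-dien-1-yl]-2-methyl-1,3-dioxolane | CC1(C)OC1CC/C(C)=C/CC/C(C)=C/CCC2(C)OCCO2
F6 | step 2 | (4E,8E)-4,8-dimethyl-11-(2-methyl-1,3-dioxolan-2-yl)undeca-4,8-dienal | O=CCC/C(C)=C/CC/C(C)=C/CCC1(C)OCCO1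
F7 | step 2 | ethyl (2E,6E,10E)-2,6,10-trimethyl-13-(2-methyl-1,3-dioxolan-2-yl)trideca-2,6,10-trienoate | CCOC(=O)/C(C)=C/CC/C(C)=C/CC/C(C)=C/CCC1(C)OCCO1
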